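The route rests on unmasking the trans-fused A/B unit (methylcyclopentane A on the eight-membered ring B) from a cis-fused cyclohexane/cycloheptene. In tetracyclic cis-diol monomesylate 30 the tertiary allylic alcohol sits on C1 (later the methylene-bearing carbon of ring B) and the equatorial mesylate on C8; base makes the ring-fusion bond C1–C7 migrate to C8. This one operation contracts the cyclohexane to ring A, expands the seven-membered ring to ring B, inverts C8 to give the trans C7–C8 fusion and releases the C1 ketone conjugated to C2=C3 of ring C. Compound 30 comes from a trans-hydrindane enol triflate and a cis-2-alkyl-3-methylcyclohexanone through aldol condensation, intramolecular Stille–Kelly coupling and face-selective dihydroxylation.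

Key step: step 18

Atom labels (target): ring B = C1(=C25H2)–C2=C3–C4(CH3)–C5–C6–C7–C8; ring A = C7–C8–C9–C10–C11(CH3); ring C = C2–C3–C12–C13(CH3)–C14–C15; ring D = C13–C16(OH)–C17–C18(i-Pr)–C14.
Remark: the catalyst and ligand antipodes in steps 1, 3, 8 and 11 are those that deliver the configurations drawn, and diene 6 is taken as a catalogue reagent (otherwise one step from methyl vinyl ketone with TBSOTf/Et3N).

Step 1
Reactants: 1 3-methylbutanal; 2 2-(triphenyl-λ5-phosphanylidene)propanal
Product: 4 (S,E)-4-(hydroxymethyl)-2,5-dimethylhex-2-enal, via (R)-2-(hydroxymethyl)-3-methylbutanal 3 (not isolated)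
Conditions: aq. CH2O, α,α-diphenylprolinol TMS ether (10 mol%), pH 7 buffer, toluene, rt; then 2, CH2Cl2, 40 °C
Reagents that add atoms: formaldehyde, C=O
Why: Enamine-catalysed α-hydroxymethylation (cross-aldol with formaldehyde) should set C18 under catalyst control, and the stabilised formyl ylide traps the labile β-hydroxy aldehyde as the (E)-2-methyl enal (Wittig olefination).

Step 2
Reactants: 4 (S,E)-4-(hydroxymethyl)-2,5-dimethylhex-2-enal
Product: 5 (S,E)-4-(iodomethyl)-2,5-dimethylhex-2-enal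
Conditions: I2, PPh3, imidazole, CH2Cl2, 0 °C
Reagents that add atoms: iodine, II
Why: Appel iodination converts the primary alcohol into the iodide without touching the enal or the adjacent stereocentre.

Step 3
Reactants: 5 (S,E)-4-(iodomethyl)-2,5-dimethylhex-2-enal; 6 2-(tert-butyldimethylsilyloxy)buta-1,3-diene
Product: 7 (1R,6S)-4-(tert-butyldimethylsilyloxy)-6-[(2S)-1-iodo-3-methylbutan-2-yl]-1-methylcyclohex-3-ene-1-carbaldehyde
Conditions: oxazaborolidinium triflimide from (S)-diphenylprolinol/o-tolylboroxine and Tf2NH (20 mol%), CH2Cl2, −78 → −20 °C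
Reagents that add atoms: none
Why: In this Lewis-acid-catalysed Diels–Alder reaction the 2-silyloxy diene adds "para" to the formyl-bearing carbon, the (E)-geometry of 5 becomes the trans C13-formyl/C14-side-chain relationship of the future trans-hydrindane, and the enal face is chosen by the chiral catalyst.

Step 4
Reactants: 7 the Diels–Alder adduct
Product: 8 (3S,3aS,7aR)-5-(tert-butyldimethylsilyloxy)-7a-methyl-3-(propan-2-yl)-2,3,3a,4,7,7a-hexahydro-1H-inden-1-ol (C16 carbinol epimers)
Conditions: SmI2 (2.5 equiv), HMPA, THF, −78 → 0 °C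
Reagents that add atoms: none
Why: Samarium Barbier cyclisation of the alkyl iodide onto the neopentyl aldehyde closes ring D trans to ring C, and the carbinol configuration is left open because steps 5 and 6 reset it.

Step 5
Reactants: 8 the hydrindenol epimers
Product: 9 (3S,3aS,7aR)-5-(tert-butyldimethylsilyloxy)-7a-methyl-3-(propan-2-yl)-2,3,3a,4,7,7a-hexahydro-1H-inden-1-one
Conditions: DMP, NaHCO3, CH2Cl2, 0 °C → rt
Reagents that add atoms: none
Why: Periodinane oxidation (Dess–Martin type) converges both carbinol epimers on the single C16 ketone under buffered conditions that spare the silyl enol ether.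

Step 6
Reactants: 9 the C16 ketone
Product: 10 (1R,3S,3aS,7aR)-5-(tert-butyldimethylsilyloxy)-7a-methyl-3-(propan-2-yl)-2,3,3a,4,7,7a-hexahydro-1H-inden-1-ol
Conditions: NaBH4, MeOH/THF, −20 °C
Reagents that add atoms: none
Why: Borohydride reduction should deliver hydride from the face opposite the angular C21 methyl, giving the C16 alcohol cis to that methyl as in 17-keto steroid reductions.

Step 7
Reactants: 10 the C16 β-alcohol
Product: 11 (1R,3S,3aS,7aR)-1,5-bis(tert-butyldimethylsilyloxy)-7a-methyl-3-(propan-2-yl)-2,3,3a,4,7,7a-hexahydro-1H-indene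
Conditions: TBSOTf, 2,6-lutidine, CH2Cl2, −78 → 0 °C
Reagents that add atoms: tert-butyldimethylsilyl triflate, CC(C)(C)[Si](C)(C)OS(=O)(=O)C(F)(F)F
Why: Silylation with the reactive silyl triflate protects the hindered O16 for the base- and oxidant-mediated steps that follow.

Step 8
Reactants: 11 the bis-silyl compound; 12 (E)-but-2-enal
Product: 14 (1R,3S,3aS,7aR)-1-(tert-butyldimethylsilyloxy)-6-[(2S)-4,4-dimethoxybutan-2-yl]-7a-methyl-3-(propan-2-yl)octahydro-5H-inden-5-one (C3 epimers), via keto aldehyde 13 (not isolated)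
Conditions: 5-benzyl-2-tert-butyl-3-methylimidazolidin-4-one·2,4-dinitrobenzenesulfonic acid (20 mol%), t-BuOH/i-PrOH, H2O (2 equiv), −20 °C; then HC(OMe)3, MeOH, PPTS, rt
Reagents that add atoms: trimethyl orthoformate, COC(OC)OC
Why: In this iminium-catalysed Mukaiyama–Michael addition the imidazolidinone shields one face of the crotonaldehyde iminium ion, so the enol silane (nucleophilic at C3 only) creates C4 under catalyst control, the C3 epimers being erased in step 9, and in-situ acetalisation masks the aldehyde.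

Step 9
Reactants: 14 the keto acetal
Product: 16 (1R,3S,3aS,7aR)-1-(tert-butyldimethylsilyloxy)-6-[(2S)-4,4-dimethoxybutan-2-yl]-7a-methyl-3-(propan-2-yl)-2,3,3a,4,7,7a-hexahydro-1H-inden-5-yl trifluoromethanesulfonate, via bromomagnesium enolate 15 (not isolated)
Conditions: i-Pr2NMgBr (1.3 equiv), Et2O, 23 °C, 12 h; then PhNTf2, THF/DMPU, 0 → 23 °C
Reagents that add atoms: bromomagnesium diisopropylamide, CC(C)N([Mg]Br)C(C)C (MgBr in intermediate 15 only); N-phenylbis(trifluoromethanesulfonimide), O=S(=O)(N(c1ccccc1)S(=O)(=O)C(F)(F)F)C(F)(F)F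
Why: Equilibrating magnesium enolate formation favours the more substituted C2=C3 enolate, which is also the direction a trans-fused hydrindan-5-one prefers (away from the ring fusion), and O-triflation fixes it as the tetrasubstituted enol triflate (thermodynamic enolate trapping).

Step 10
Reactants: 16 the enol triflate acetal
Product: 17 (1R,3S,3aS,7aR)-1-(tert-butyldimethylsilyloxy)-7a-methyl-6-[(2S)-4-oxobutan-2-yl]-3-(propan-2-yl)-2,3,3a,4,7,7a-hexahydro-1H-inden-5-yl trifluoromethanesulfonate
Conditions: PPTS, acetone/H2O, 45 °C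
Reagents that add atoms: water, O
Why: Mild acid-catalysed acetal hydrolysis unmasks the C6 aldehyde while the enol triflate and the silyl ether survive.

Step 11
Reactants: 18 cyclohex-2-en-1-one; 17 the triflate aldehyde
Product: 20 aldol adduct (C6 carbinol bonded to C7 of a (3S)-3-methyl-2-oxocyclohexyl ring; C7/C11 trans; C6 epimers), via zinc enolate 19 (not isolated)
Conditions: 18 (2 equiv), Me2Zn, Cu(OTf)2 (2 mol%), chiral phosphoramidite (4 mol%), toluene, −30 °C; then 17, −30 → 0 °C
Reagents that add atoms: dimethylzinc, C[Zn]C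
Why: Copper/phosphoramidite-catalysed asymmetric conjugate addition of dimethylzinc sets C11, and the zinc enolate, nucleophilic only at C7, adds to the aldehyde (tandem conjugate addition–aldol), the C6 and C7 centres being reset in steps 12 and 13.

Step 12
Reactants: 20 the aldol adduct
Product: 22 (E)-alkylidene ketone (C6=C7 exocyclic to the 3-methylcyclohexanone), via aldol mesylate 21 (not isolated)
Conditions: MsCl, Et3N, CH2Cl2, 0 °C; then DBU, rt
Reagents that add atoms: methanesulfonyl chloride, CS(=O)(=O)Cl (in intermediate 21 only)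
Why: Mesylation followed by E1cB elimination gives the (E)-enone under conditions mild enough to keep the double bond exocyclic, so that C11 is not erased.

Step 13
Reactants: 22 the (E)-alkylidene ketone
Product: 24 cis-ketone (the C7 side chain and the C11 methyl cis on the cyclohexanone; (1S,2S)-2-methyl-6-oxocyclohexyl unit), via lithium enolate 23 (not isolated)
Conditions: LiBH(s-Bu)3, THF, −78 °C; then AcOH/THF, −78 °C
Reagents that add atoms: lithium tri-sec-butylborohydride, [Li+].CCC(C)[BH-](C(C)CC)C(C)CC (lithium in intermediate 23 only)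
Why: 1,4-Hydride addition to the exocyclic C6, then kinetic protonation of the C1–C7 enolate anti to the C11 methyl (held pseudoaxial by A(1,2) strain), should place C7–H trans to the methyl and hence the C6 chain cis to it (conjugate reduction with kinetic protonation).

Step 14
Reactants: 24 the cis-ketone
Product: 26 bis(enol triflate) (C2 triflate on ring C; C1 triflate with C1=C8 on the methylcyclohexene), via potassium enolate 25 (not isolated)
Conditions: KHMDS, THF, −78 °C; then PhNTf2, −78 → 0 °C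
Reagents that add atoms: potassium hexamethyldisilazide, [K+].C[Si](C)(C)[N-][Si](C)(C)C (potassium in intermediate 25 only); N-phenylbis(trifluoromethanesulfonimide), O=S(=O)(N(c1ccccc1)S(=O)(=O)C(F)(F)F)C(F)(F)F
Why: Kinetic deprotonation occurs at the unhindered C8 methylene and not at the tertiary C7–H, so O-triflation gives the C1=C8 enol triflate without epimerising C7 (kinetic enolate trapping).

Step 15
Reactants: 26 the bis(enol triflate)
Product: 28 6-7-6-5 tetracyclic diene (C8=C1–C2=C3; 4S,7S,11S,13R,14S,16R,18S; O16-TBS), via alkenylstannane 27 (not isolated)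
Conditions: Pd(PPh3)4 (10 mol%), Me3SnSnMe3 (1.1 equiv), LiCl, 1,4-dioxane, 100 °C, high dilution
Reagents that add atoms: hexamethylditin, C[Sn](C)(C)[Sn](C)(C)C (in intermediate 27 only)
Why: In this Stille–Kelly coupling Pd(0) inserts first into the less hindered C1 triflate, the ditin converts it into the alkenylstannane, and intramolecular Stille coupling with the tetrasubstituted C2 triflate closes the seven-membered ring through the C1–C2 bond without touching a stereocentre.

Step 16
Reactants: 28 the tetracyclic diene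
Product: 29 (1S,8S)-cis-diol of 28 (tertiary C1–OH and secondary C8–OH; both anti to C6)
Conditions: OsO4 (5 mol%), NMO, acetone/H2O, 0 °C → rt
Reagents that add atoms: osmium tetroxide, O=[Os](=O)(=O)=O; N-methylmorpholine N-oxide, C[N+]1([O-])CCOCC1; water, O
Why: Catalytic osmylation should attack the trisubstituted C1=C8 bond rather than the hindered tetrasubstituted C2=C3 bond, from the face opposite the pseudoaxial C7–C6 bond and the C11 methyl, giving the cis-diol anti to C6 (suprafacial dihydroxylation).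

Step 17
Reactants: 29 the cis-diol
Product: 30 C8 monomesylate of diol 29
Conditions: MsCl, Et3N, CH2Cl2, −20 °C
Reagents that add atoms: methanesulfonyl chloride, CS(=O)(=O)Cl
Why: Only the secondary C8 hydroxyl is sulfonylated, because the tertiary allylic C1 hydroxyl is too hindered under these conditions (selective mesylation).

Step 18
Reactants: 30 the diol monomesylate
Product: 31 5-8-6-5 enone (C1 ketone conjugated to C2=C3; trans A/B fusion; O16-TBS)
Conditions: KOt-Bu, t-BuOH/THF, 0 → 25 °C
Reagents that add atoms: none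
Why: The base deprotonates the tertiary C1 alcohol, and the C1–C7 σ-bond, antiperiplanar to the equatorial C8–OMs bond, migrates to C8 as mesylate leaves while C1 becomes the ketone (concerted semipinacol shift). The closest known reaction type is the base-induced pinacol-type rearrangement of cis-fused decalin-diol monosulfonates to hydroazulenones, here one carbon larger (bicyclo[5.4.0] to bicyclo[6.3.0]). Ring A is closed by the 1,2-alkyl shift itself (C7–C8 bond formation, contraction of the cyclohexane) and ring B arises by the simultaneous one-carbon expansion of the cycloheptene; no other ring-forming bond is made. C8 is the only centre that changes: it is inverted by backside displacement, so its configuration derives from the C8–O bond set in step 16, while C7 migrates with retention, which together give the trans A/B fusion with the C11 methyl cis to C6. The step needs migration of C7 rather than of the alkenyl carbon C2, epoxide closure or E2 elimination: the cis-diol geometry rules out the epoxide, and the chair anchored by the equatorial C11 methyl (the flipped chair has a syn-diaxial C2/methyl contact) keeps the mesylate equatorial, so only the ring bond C1–C7 is antiperiplanar to it and no C9–H is. The ketone formed is also the thermodynamically preferred C8 epimer (C1 trans to C6), so the base should not erode the new centre.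

Step 19
Reactants: 31 the enone
Product: 32 O16-TBS ether of the target (C25=C1–C2=C3 diene)
Conditions: Ph3PCH3Br, KOt-Bu, toluene, 80 °C
Reagents that add atoms: methylenetriphenylphosphorane, C=P(c1ccccc1)(c1ccccc1)c1ccccc1
Why: Wittig methylenation of the C1 ketone installs the exocyclic methylene, and C8 is not at risk because its configuration is the thermodynamic one.

Step 20
Reactants: 32 the silyl ether
Product: 33 target alcohol CNP0544018.1
Conditions: TBAF, THF, 50 °C
Reagents that add atoms: none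
Why: Fluoride cleaves the Si–O16 bond with retention at carbon and leaves the acid-sensitive diene untouched (desilylation).

Compound list
1 | 3-methylbutanal | CC(C)CC=O | starting material
2 | 2-(triphenyl-λ5-phosphanylidene)propanal | CC(C=O)=P(c1ccccc1)(c1ccccc1)c1ccccc1 | starting material
3 | (R)-2-(hydroxymethyl)-3-methylbutanal | O=C[C@@H](CO)C(C)C | intermediate (not isolated)
4 | (S,E)-4-(hydroxymethyl)-2,5-dimethylhex-2-enal | O=C/C(C)=C/[C@@H](CO)C(C)C | intermediate
5 | (S,E)-4-(iodomethyl)-2,5-dimethylhex-2-enal | O=C/C(C)=C/[C@@H](CI)C(C)C | intermediate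
6 | 2-(tert-butyldimethylsilyloxy)buta-1,3-diene | C=CC(=C)O[Si](C)(C)C(C)(C)C | starting material
7 | (1R,6S)-4-(tert-butyldimethylsilyloxy)-6-[(2S)-1-iodo-3-methylbutan-2-yl]-1-methylcyclohex-3-ene-1-carbaldehyde | CC(C)(C)[Si](C)(C)OC1=CC[C@@](C)(C=O)[C@H]([C@@H](CI)C(C)C)C1 | intermediate
8 | (3S,3aS,7aR)-5-(tert-butyldimethylsilyloxy)-7a-methyl-3-(propan-2-yl)-2,3,3a,4,7,7a-hexahydro-1H-inden-1-ol (trans-fused; C1 epimers) | CC(C)(C)[Si](C)(C)OC1=CC[C@@]2(C)C(O)C[C@@H](C(C)C)[C@@H]2C1 | intermediate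
9 | (3S,3aS,7aR)-5-(tert-butyldimethylsilyloxy)-7a-methyl-3-(propan-2-yl)-2,3,3a,4,7,7a-hexahydro-1H-inden-1-one | CC(C)(C)[Si](C)(C)OC1=CC[C@@]2(C)C(=O)C[C@@H](C(C)C)[C@@H]2C1 | intermediate
10 | (1R,3S,3aS,7aR)-5-(tert-butyldimethylsilyloxy)-7a-methyl-3-(propan-2-yl)-2,3,3a,4,7,7a-hexahydro-1H-inden-1-ol (OH cis to the angular methyl) | CC(C)(C)[Si](C)(C)OC1=CC[C@@]2(C)[C@H](O)C[C@@H](C(C)C)[C@@H]2C1 | intermediate
11 | (1R,3S,3aS,7aR)-1,5-bis(tert-butyldimethylsilyloxy)-7a-methyl-3-(propan-2-yl)-2,3,3a,4,7,7a-hexahydro-1H-indene | CC(C)(C)[Si](C)(C)OC1=CC[C@@]2(C)[C@H](O[Si](C)(C)C(C)(C)C)C[C@@H](C(C)C)[C@@H]2C1 | intermediate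
12 | (E)-but-2-enal | C/C=C/C=O | starting material
13 | (1R,3S,3aS,7aR)-1-(tert-butyldimethylsilyloxy)-7a-methyl-6-[(2S)-4-oxobutan-2-yl]-3-(propan-2-yl)octahydro-5H-inden-5-one (C6 epimers) | O=C1C([C@@H](C)CC=O)C[C@@]2(C)[C@H](O[Si](C)(C)C(C)(C)C)C[C@@H](C(C)C)[C@@H]2C1 | intermediate (not isolated)
14 | (1R,3S,3aS,7aR)-1-(tert-butyldimethylsilyloxy)-6-[(2S)-4,4-dimethoxybutan-2-yl]-7a-methyl-3-(propan-2-yl)octahydro-5H-inden-5-one (C6 epimers) | O=C1C([C@@H](C)CC(OC)OC)C[C@@]2(C)[C@H](O[Si](C)(C)C(C)(C)C)C[C@@H](C(C)C)[C@@H]2C1 | intermediate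
15 | bromomagnesium C5=C6 enolate of 14 | Br[Mg]OC1=C([C@@H](C)CC(OC)OC)C[C@@]2(C)[C@H](O[Si](C)(C)C(C)(C)C)C[C@@H](C(C)C)[C@@H]2C1 | intermediate (not isolated)
16 | (1R,3S,3aS,7aR)-1-(tert-butyldimethylsilyloxy)-6-[(2S)-4,4-dimethoxybutan-2-yl]-7a-methyl-3-(propan-2-yl)-2,3,3a,4,7,7a-hexahydro-1H-inden-5-yl trifluoromethanesulfonate | FC(F)(F)S(=O)(=O)OC1=C([C@@H](C)CC(OC)OC)C[C@@]2(C)[C@H](O[Si](C)(C)C(C)(C)C)C[C@@H](C(C)C)[C@@H]2C1 | intermediate
17 | (1R,3S,3aS,7aR)-1-(tert-butyldimethylsilyloxy)-7a-methyl-6-[(2S)-4-oxobutan-2-yl]-3-(propan-2-yl)-2,3,3a,4,7,7a-hexahydro-1H-inden-5-yl trifluoromethanesulfonate | FC(F)(F)S(=O)(=O)OC1=C([C@@H](C)CC=O)C[C@@]2(C)[C@H](O[Si](C)(C)C(C)(C)C)C[C@@H](C(C)C)[C@@H]2C1 | intermediate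
18 | cyclohex-2-en-1-one | O=C1C=CCCC1 | starting material
19 | methylzinc (S)-3-methylcyclohex-1-en-1-olate | C[Zn]OC1=C[C@@H](C)CCC1 | intermediate (not isolated)
20 | aldol adduct: 17 in which the aldehyde carbon is CH(OH) bonded to C1 of a (2S)-2-methyl-6-oxocyclohexyl ring (1,2-trans; carbinol epimers) | FC(F)(F)S(=O)(=O)OC1=C([C@@H](C)CC(O)[C@H]3C(=O)CCC[C@@H]3C)C[C@@]2(C)[C@H](O[Si](C)(C)C(C)(C)C)C[C@@H](C(C)C)[C@@H]2C1 | intermediate
21 | O-mesylate of aldol adduct 20 | FC(F)(F)S(=O)(=O)OC1=C([C@@H](C)CC(OS(C)(=O)=O)[C@H]3C(=O)CCC[C@@H]3C)C[C@@]2(C)[C@H](O[Si](C)(C)C(C)(C)C)C[C@@H](C(C)C)[C@@H]2C1 | intermediate (not isolated)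
22 | enone: hydrindenyl triflate bearing a (2S,4E)-4-[(2S)-2-methyl-6-oxocyclohexylidene]butan-2-yl group | FC(F)(F)S(=O)(=O)OC1=C([C@@H](C)C/C=C3/C(=O)CCC[C@@H]3C)C[C@@]2(C)[C@H](O[Si](C)(C)C(C)(C)C)C[C@@H](C(C)C)[C@@H]2C1 | intermediate
23 | lithium C1–C7 enolate from 22 | FC(F)(F)S(=O)(=O)OC1=C([C@@H](C)CCC3=C(O[Li])CCC[C@@H]3C)C[C@@]2(C)[C@H](O[Si](C)(C)C(C)(C)C)C[C@@H](C(C)C)[C@@H]2C1 | intermediate (not isolated)
24 | cis-ketone: hydrindenyl triflate bearing a (2S)-4-[(1S,2S)-2-methyl-6-oxocyclohexyl]butan-2-yl group | FC(F)(F)S(=O)(=O)OC1=C([C@@H](C)CC[C@@H]3C(=O)CCC[C@@H]3C)C[C@@]2(C)[C@H](O[Si](C)(C)C(C)(C)C)C[C@@H](C(C)C)[C@@H]2C1 | intermediate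
25 | potassium C1=C8 enolate of 24 | FC(F)(F)S(=O)(=O)OC1=C([C@@H](C)CC[C@@H]3C(O[K])=CCC[C@@H]3C)C[C@@]2(C)[C@H](O[Si](C)(C)C(C)(C)C)C[C@@H](C(C)C)[C@@H]2C1 | intermediate (not isolated)
26 | bis(enol triflate): hydrindenyl triflate bearing a (2S)-4-[(1S,6S)-6-methyl-2-(trifluoromethanesulfonyloxy)cyclohex-2-en-1-yl]butan-2-yl group | FC(F)(F)S(=O)(=O)OC1=C([C@@H](C)CC[C@@H]3C(OS(=O)(=O)C(F)(F)F)=CCC[C@@H]3C)C[C@@]2(C)[C@H](O[Si](C)(C)C(C)(C)C)C[C@@H](C(C)C)[C@@H]2C1 | intermediate
27 | alkenylstannane: 26 with the cyclohexenyl triflate replaced by SnMe3 | FC(F)(F)S(=O)(=O)OC1=C([C@@H](C)CC[C@@H]3C([Sn](C)(C)C)=CCC[C@@H]3C)C[C@@]2(C)[C@H](O[Si](C)(C)C(C)(C)C)C[C@@H](C(C)C)[C@@H]2C1 | intermediate (not isolated)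
28 | (4S,7S,11S,13R,14S,16R,18S)-6-7-6-5 tetracyclic diene (C8=C1–C2=C3; C7–H and C11–H cis; O16-TBS) | C1=C2C3=C(C[C@@]4(C)[C@H](O[Si](C)(C)C(C)(C)C)C[C@@H](C(C)C)[C@@H]4C3)[C@@H](C)CC[C@H]2[C@@H](C)CC1 | intermediate
29 | (1S,4S,7S,8S,11S,13R,14S,16R,18S)-1,8-cis-diol of 28 (cis-fused 6-7 junction; both OH anti to C6) | O[C@@H]1[C@@]2(O)C3=C(C[C@@]4(C)[C@H](O[Si](C)(C)C(C)(C)C)C[C@@H](C(C)C)[C@@H]4C3)[C@@H](C)CC[C@H]2[C@@H](C)CC1 | intermediate
30 | C8 monomesylate of diol 29 | CS(=O)(=O)O[C@@H]1[C@@]2(O)C3=C(C[C@@]4(C)[C@H](O[Si](C)(C)C(C)(C)C)C[C@@H](C(C)C)[C@@H]4C3)[C@@H](C)CC[C@H]2[C@@H](C)CC1 | intermediate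
31 | (4S,7S,8S,11S,13R,14S,16R,18S)-5-8-6-5 enone (C1 ketone; trans A/B; O16-TBS) | O=C1C2=C(C[C@@]3(C)[C@H](O[Si](C)(C)C(C)(C)C)C[C@@H](C(C)C)[C@@H]3C2)[C@@H](C)CC[C@@H]2[C@@H]1CC[C@@H]2C | intermediate
32 | O16-tert-butyldimethylsilyl ether of the target | C=C1C2=C(C[C@@]3(C)[C@H](O[Si](C)(C)C(C)(C)C)C[C@@H](C(C)C)[C@@H]3C2)[C@@H](C)CC[C@@H]2[C@@H]1CC[C@@H]2C | intermediate
33 | CNP0544018.1, the (4S,7S,8S,11S,13R,14S,16R,18S)-dienol | C=C1C2=C(C[C@@]3(C)[C@H](O)C[C@@H](C(C)C)[C@@H]3C2)[C@@H](C)CC[C@@H]2[C@@H]1CC[C@@H]2C | target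

Total step count: 20. Longest linear sequence: 20 steps (1 → 33; cyclohexenone 18 enters within step 11).

Steps most likely to fail

1. Step 15 (Stille–Kelly ring closure). Oxidative addition into the flanked tetrasubstituted C2 triflate may be too slow, so the mono-stannane could be protodestannylated or couple intermolecularly instead of closing the seven-membered ring. The fallback replaces tin coupling by carbene cross-coupling and sets out from ketone 24. Condensation with tosylhydrazide gives the N-tosylhydrazone F1. With Pd2(dba)3/XPhos and LiOt-Bu in dioxane at 100 °C this forms the diazo compound F2 (not isolated), whose palladium carbene inserts into the alkenyl–palladium bond formed from the C2 triflate. β-Hydride elimination toward C8 then gives diene 28 (intramolecular Barluenga coupling), where the route is rejoined.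

2. Step 9 (thermodynamic enol triflate). Enolisation could leak toward C15, or equilibration could stay incomplete, which would put the triflate on the wrong side of the ketone. The fallback generates the enolate regiospecifically by conjugate addition and sets out from bis-silyl compound 11. A BF3·OEt2-mediated Mukaiyama aldol reaction with acetaldehyde gives the β-hydroxy ketone F3. Dehydration with methyl N-(triethylammoniosulfonyl)carbamate gives the (E)-ethylidene ketone F4. Copper-catalysed asymmetric conjugate addition of (1,3-dioxolan-2-ylmethyl)magnesium bromide (CuBr·SMe2, chiral ferrocenyl diphosphine) creates C4 and the C2=C3 magnesium enolate, which N-(5-chloropyridin-2-yl)triflimide traps as the dioxolane enol triflate F5. PPTS in wet acetone then gives aldehyde 17, where the route is rejoined.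

3. Step 3 (Diels–Alder reaction). The trisubstituted, γ-branched enal may react sluggishly or with poor facial selectivity under the catalyst. The fallback uses a more nucleophilic diene and an enone intermediate, and sets out from iodide 5. Cycloaddition with (E)-1-methoxy-3-(trimethylsilyloxy)buta-1,3-diene (ZnCl2 or a Cr(III)–salen catalyst) gives the methoxy silyl enol ether F6. Trifluoroacetic acid unveils the cyclohexenone aldehyde F7. Copper hydride conjugate reduction with [(Ph3P)CuH]6 in the presence of TBSCl gives silyl enol ether 7, where the route is rejoined.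

Further compounds
F1 | step 15 | N-tosylhydrazone of cis-ketone 24 | FC(F)(F)S(=O)(=O)OC1=C([C@@H](C)CC[C@@H]3C(=NNS(=O)(=O)c4ccc(C)cc4)CCC[C@@H]3C)C[C@@]2(C)[C@H](O[Si](C)(C)C(C)(C)C)C[C@@H](C(C)C)[C@@H]2C1
F2 | step 15 | diazo compound derived from F1 (not isolated) | FC(F)(F)S(=O)(=O)OC1=C([C@@H](C)CC[C@@H]3C(=[N+]=[N-])CCC[C@@H]3C)C[C@@]2(C)[C@H](O[Si](C)(C)C(C)(C)C)C[C@@H](C(C)C)[C@@H]2C1
F3 | step 9 | (1R,3S,3aS,7aR)-1-(tert-butyldimethylsilyloxy)-6-(1-hydroxyethyl)-7a-methyl-3-(propan-2-yl)octahydro-5H-inden-5-one (diastereomers) | O=C1C(C(C)O)C[C@@]2(C)[C@H](O[Si](C)(C)C(C)(C)C)C[C@@H](C(C)C)[C@@H]2C1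
F4 | step 9 | (1R,3S,3aS,7aR,6E)-1-(tert-butyldimethylsilyloxy)-6-ethylidene-7a-methyl-3-(propan-2-yl)octahydro-5H-inden-5-one | O=C1/C(=C/C)C[C@@]2(C)[C@H](O[Si](C)(C)C(C)(C)C)C[C@@H](C(C)C)[C@@H]2C1
F5 | step 9 | (1R,3S,3aS,7aR)-1-(tert-butyldimethylsilyloxy)-6-[(2S)-1-(1,3-dioxolan-2-yl)propan-2-yl]-7a-methyl-3-(propan-2-yl)-2,3,3a,4,7,7a-hexahydro-1H-inden-5-yl trifluoromethanesulfonate | FC(F)(F)S(=O)(=O)OC1=C([C@@H](C)CC3OCCO3)C[C@@]2(C)[C@H](O[Si](C)(C)C(C)(C)C)C[C@@H](C(C)C)[C@@H]2C1
F6 | step 3 | (1S,6S)-6-[(2S)-1-iodo-3-methylbutan-2-yl]-2-methoxy-1-methyl-4-(trimethylsilyloxy)cyclohex-3-ene-1-carbaldehyde (C2 epimers) | COC1C=C(O[Si](C)(C)C)C[C@@H]([C@@H](CI)C(C)C)[C@]1(C)C=O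
F7 | step 3 | (1R,6S)-6-[(2S)-1-iodo-3-methylbutan-2-yl]-1-methyl-4-oxocyclohex-2-ene-1-carbaldehyde | O=C[C@]1(C)C=CC(=O)C[C@H]1[C@@H](CI)C(C)C
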